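# Sequoiaflavone: ring B of unit 1 built from methyl coumalate

## The problem

Sequoiaflavone 28 consists of two flavone units held together by one carbon–carbon bond. Unit 1 (5-hydroxy-7-methoxy; atoms C2 to C8a, ring B C1' to C6') is joined through C3' of its ring B to C8'' of ring A of unit 2 (5'',7'',4'''-trihydroxy). There is no stereocentre, so no part of the structure has to control another in space. The task is regiochemical and comes down to telling six phenolic oxygens apart.

The biaryl bond lies between two electron-rich rings and is flanked by O4', O7'' and O1''. That is the least favourable setting for joining two finished halves by cross-coupling.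

Ring A of unit 2 is a phloroglucinol, and its pyranone must close on the oxygen ortho to the biaryl carbon. Closure on the oxygen para to it gives the 6''-linked isomer, and hot mineral acid can interconvert the two by ring opening and reclosure (Wessely–Moser rearrangement).

Only O7 is methylated. Every protecting group must therefore leave under conditions that spare an aryl methyl ether and the two C2=C3 double bonds. The finished pyranones should also not see hot alkali, which opens them.

The plan rests on the pattern of ring B of unit 1: carbon at C1', aryl at C3', oxygen at C4'. C1', C2', C5' and C6' map onto C5, C6, C3 and C4 of methyl coumalate 10, and the ester of 10 is the C1' substituent. C3'–C4' maps onto the double bond of the ketene acetal 9. The hindered biaryl bond can thus enter the synthesis as the unhindered benzylic bond of arylacetic acid 7.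

## Retrosynthesis

**28 ⇒ 27.**
- The last cut removes four O–benzyl bonds (O4', O5'', O7'', O4''').
- Benzyl is preferred to methyl because one methyl ether has to stay. It is preferred to acetal groups because acid is used twice on the way.
- The chelated 5-OH needs no protection.
- The forward hydrogenolysis must stop before the C2=C3 bonds are touched.

**27 ⇒ 26 ⇒ 21 + 23.**
- The unit 1 pyranone is opened at O1–C2 to give diketone 26, then at C2–C3 to give acid 21 and acetophenone 23.
- The neighbouring cut at C2–C1' would need another coupling on a crowded ring.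
- A chalcone route would need ring B at the aldehyde level, two redox steps away from the ester that the key step delivers.
- The cut removes a whole benzopyranone, and 23 is one step from commercial 22.
- Because 23 is symmetric, either hydroxyl closes to the same flavone.
- The forward step requires carbon acylation of polyanion 25 by acid chloride 24.

**21 ⇒ 20 ⇒ 18 + 19.**
- The unit 2 pyranone is cut at O1''–C2'' (oxidative closure of chalcone 20) and at C2''=C3'' (aldol condensation of 18 with commercial aldehyde 19).
- Compound 18 carries both a nucleophilic acetyl group and an electrophilic ester. The acetyl group must be used up before the ester is activated, so unit 2 is built first.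
- The alkali needed for the aldol step also saponifies the ester, which gives the oxidation level needed for unit 1 without a separate step.
- Compound 18 has a single free hydroxyl, so only the 8''-linked flavone can form.

**18 ⇒ 17 ⇒ 15 ⇒ 14.**
- Two O–benzyl bonds, the C4a''–C4'' aryl–acetyl bond and a carbon–iodine bond are removed in turn.
- A Lewis-acid acylation is the neighbouring option, but it endangers the benzyl ether.
- The two free positions of the phloroglucinol ring of 14 are equivalent, so mono-iodination can give only 15.
- A Stille coupling then delivers enol ether 16. One acid treatment unmasks the ketone and strips both MOM groups.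
- In 17 the hydroxyl beside the acetyl group is chelated and is left alone by benzylation.
- The oxygen para to the biaryl carbon (future O5'') stays benzylated throughout. This is what fixes the 8''-linkage.

**14 ⇒ 9 + 10 (key disconnection).**
- Ring B is cut at C2'–C3' and C4'–C5'.
- The obvious neighbour is the C3'–C8'' bond itself. That cut requires a coupling flanked by three ortho oxygens, with a 2,6-dialkoxyaryl metal partner that is prone to protodemetalation.
- No other pair of ring B bonds leads to a purchasable six-atom building block.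
- The cut removes one ring and two skeletal bonds. It leaves commercial 10 and a single arene with a two-carbon side chain.
- The forward reaction must deliver one orientation (aryl meta, oxygen para to the ester), lose the lactone bridge by decarboxylation, and aromatise by loss of one silyloxy group.

**9 ⇒ 7 ⇒ 5 ⇒ 3 ⇒ 2 ⇒ 1.**
- The ketene acetal is the doubly silylated enediolate 8 of acid 7.
- Acid 7 is the oxidation product of alcohol 5.
- The aryl–CH2 bond of 5 is cut to aryllithium 4, which forms between the two MOM ethers of 3 and takes up a two-carbon epoxide electrophile. This is one step shorter than allylation followed by cleavage.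
- Compound 3 goes back through phenol 2 to phloroglucinol 1. MOM is placed on the two oxygens that must be freed later, and benzyl on the one that must stay blocked.

**23 ⇒ 22.** The O7–methyl bond is cut. In 22 only the hydroxyl para to the ketone is free of chelation, so a single methylation places the methyl group before any valuable material is involved.

## Roads not taken

**Alternative 1:** The cut is O1–C8a of the unit 1 pyranone, made by nucleophilic aromatic substitution.
- *Forward step:* the enolate of 1-(2,6-difluoro-4-methoxyphenyl)ethanone A1 would be acylated with 24 to give diketone A2. The enolate oxygen of A2 then displaces one ortho fluorine under a mild carbonate base in a dipolar aprotic solvent and gives the 5-fluoroflavone A3.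
- *Merits:* A1 has no acidic hydroxyl, so its acylation is cleaner than that of polyanion 25. Closure needs no acid, so the benzyl ethers are never at risk. The two fluorines are equivalent. In these respects this road is better than steps 13 and 14.
- *Weak points:* A3 is not yet at the oxygenation pattern of the target. C5–F must be exchanged for oxygen in a second displacement. That ring has meanwhile gained the donor O1, and the alkoxide and heat required can also attack C2 of either pyranone. The endgame gains one step, and it is the harshest one.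
- *Comparison:* this road does nothing for the biaryl bond and would have to borrow 21 from the present plan or from a cross-coupling. The chosen plan starts from 23, which already carries the right oxygens, and keeps a protected stepwise acylation in reserve.

**Alternative 2:** The cut is C8''–C7'' in ring A of unit 2.
- *Forward step:* methyl 6-[2-(benzyloxy)-5-bromophenyl]-3,5-dioxohexanoate A4 is treated with an alkoxide base. Its benzylic C6 attacks the ester carbon and gives the arylphloroglucinol A5.
- *Merits:* it shares the central merit of the chosen plan, since the biaryl bond again starts as a benzylic bond. It reaches a biaryl in fewer steps, needs no sealed tube, and avoids a moisture-sensitive ketene acetal. On step count to the biaryl it is ahead.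
- *Weak points:* C6 is the least acidic of the three methylene groups of A4, so the carbon closure has to come from a polyanion. Lactonisation through an enol oxygen to a 4-hydroxy-2-pyranone is the usual outcome for a 3,5-dioxo ester. A5 emerges with three free, air-sensitive, carbon-nucleophilic hydroxyl positions. The para oxygen must then be singled out before the 8''-linkage is safe. The bromide still has to be converted into the C2 carbon.
- *Comparison:* 14 arrives with its oxygens already differentiated and with the C2 carbon in place as an ester. This repays the extra early steps.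

**Alternative 3:** The cut is C4a–C8a in ring A of unit 1.
- *Forward step:* triacetic acid lactone A6 would be acylated at its methyl group to give the 6-(cinnamoylmethyl)-4-hydroxy-2-pyranone A7. A magnesium alkoxide opens the lactone, and the side-chain methylene attacks the former lactone carbonyl to give the 2',4',6'-trihydroxychalcone A8.
- *Merits:* A6 is cheap. Ring A and the chalcone appear in one step, and ring A needs no protecting group up to that point.
- *Weak points:* it spends the most valuable material on a ring that can be bought as 22. Reaching A7 needs ring B extended to a cinnamoyl unit, several steps beyond the ester of 14. Alkoxide can add to the enone, and an aldol mode of closure competes. O7 would have to be methylated selectively on A8 at the very end.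
- *Comparison:* like the first alternative it leaves the biaryl bond unsolved, so it cannot replace the chosen key step and would only lengthen what follows it.

Key step: step 6

Assumption: the C3'–C8'' axis has three ortho substituents, all oxygen, and the target structure carries no axial descriptor. The biaryl is therefore treated as configurationally labile, and no atropselective step is planned.

## Route

Step 1
Reactants: 1 phloroglucinol (benzene-1,3,5-triol)
Product: 2 3,5-bis(methoxymethoxy)phenol
Conditions: MOMCl (2.0 equiv), i-Pr2NEt (2.2 equiv), DMF, 0 °C to rt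
Reagents that add atoms: chloromethyl methyl ether, COCCl
Why: Williamson-type O-alkylation; the hard chloromethyl ether reacts at oxygen and not at carbon. The three hydroxyls are equivalent, so the distribution is statistical; the bis-ether is separated by chromatography and the mono-ether can be resubmitted.

Step 2
Reactants: 2 3,5-bis(methoxymethoxy)phenol
Product: 3 1-(benzyloxy)-3,5-bis(methoxymethoxy)benzene
Conditions: BnBr (1.1 equiv), K2CO3, acetone, reflux
Reagents that add atoms: benzyl bromide, BrCc1ccccc1
Why: Standard Williamson benzylation of a single phenol; MOM ethers are inert to carbonate base.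

Step 3
Reactants: 3 1-(benzyloxy)-3,5-bis(methoxymethoxy)benzene
Product: 5 2-[4-(benzyloxy)-2,6-bis(methoxymethoxy)phenyl]ethanol, via aryllithium 4 (not isolated)
Conditions: n-BuLi (1.1 equiv), THF, 0 °C; ethylene oxide (3 equiv, THF solution), −78 °C to rt; H2O
Reagents that add atoms: ethylene oxide, C1CO1
Why: Directed ortho-metalation; the position between the two MOM ethers is chelated from both sides and is favoured over the sites next to the weaker benzyloxy director. The aryllithium then opens the epoxide by SN2 attack.

Step 4
Reactants: 5 2-[4-(benzyloxy)-2,6-bis(methoxymethoxy)phenyl]ethanol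
Product: 7 [4-(benzyloxy)-2,6-bis(methoxymethoxy)phenyl]acetic acid, via arylacetaldehyde 6 (not isolated)
Conditions: TEMPO (0.2 equiv), PhI(OAc)2 (2.2 equiv), MeCN/H2O 1:1, rt
Reagents that add atoms: water, O
Why: Oxoammonium oxidation of a primary alcohol to the acid through the aldehyde hydrate. The system contains no active chlorine, so the electron-rich ring is not halogenated, and the weakly acidic medium leaves the MOM ethers intact.

Step 5
Reactants: 7 [4-(benzyloxy)-2,6-bis(methoxymethoxy)phenyl]acetic acid
Product: 9 2-[4-(benzyloxy)-2,6-bis(methoxymethoxy)phenyl]-1,1-bis(trimethylsilyloxy)ethene, via dilithium enediolate 8 (not isolated)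
Conditions: LiN(i-Pr)2 (2.2 equiv), THF, −78 to 0 °C; Me3SiCl (2.5 equiv), −78 °C to rt; pentane, filtration under Ar, concentration
Reagents that add atoms: chlorotrimethylsilane, C[Si](C)(C)Cl
Why: Double deprotonation of an arylacetic acid and O,O-silylation of the enediolate is the standard entry to bis(silyl) ketene acetals. The two oxygen substituents are identical, so no alkene geometry arises; non-aqueous work-up protects the product.

Step 6
Reactants: 9 2-[4-(benzyloxy)-2,6-bis(methoxymethoxy)phenyl]-1,1-bis(trimethylsilyloxy)ethene; 10 methyl coumalate (methyl 2-oxo-2H-pyran-5-carboxylate)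
Product: 14 methyl 3-[4-(benzyloxy)-2,6-bis(methoxymethoxy)phenyl]-4-hydroxybenzoate, via bridged lactone cycloadduct 11 (not isolated), via dihydrobenzene 12 (not isolated), via aryl trimethylsilyl ether 13 (not isolated)
Conditions: 10 (1.5 equiv), N,O-bis(trimethylsilyl)acetamide (1.2 equiv), toluene (1 M), sealed tube, 120 °C; then K2CO3 (cat.), MeOH, rt
Reagents that add atoms: none
Why: This is an inverse-electron-demand Diels–Alder reaction of a 2-pyranone followed by cycloreversion and aromatisation, the reaction type by which methyl coumalate and alkyl ketene acetals or enol ethers give para-oxygenated benzoates; the silylated, aryl-substituted dienophile is an extension within that class. The electron-poor diene C3=C4–C5=C6 of 10 meets the electron-rich alkene of 9: the aryl-bearing carbon, the nucleophilic end, bonds to C6 (β to the ester and δ to the lactone carbonyl), and the acetal carbon bonds to C3, giving 11. Ring B is therefore closed by an intermolecular [4+2] addition that forms C2'–C3' and C4'–C5', either in concert or, with this hindered partner, as a conjugate addition followed by closure of the dienolate carbon C3 on the silyloxycarbenium carbon; both paths end in 11. Retro-[4+2] expels the O1–C2 bridge as CO2 and leaves 12, in which ionisation of one silyloxy group gives a cation that is simply the C3'-protonated arene and loses that proton at once, so 13 forms irreversibly. The only selectivity needed is orientation (aryl meta and oxygen para to the ester), and the matched polarity of the two partners secures it; the stereocentres of 11 and 12 are transient, so endo/exo selectivity is irrelevant. The silylacetamide captures the liberated silanol, which would otherwise protonate unreacted 9, and the final methanolysis frees the phenol without touching MOM ethers, benzyl ether or ester.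

Step 7
Reactants: 14 methyl 3-[4-(benzyloxy)-2,6-bis(methoxymethoxy)phenyl]-4-hydroxybenzoate
Product: 15 methyl 3-[4-(benzyloxy)-3-iodo-2,6-bis(methoxymethoxy)phenyl]-4-hydroxybenzoate
Conditions: NIS (1.0 equiv), MeCN, 0 °C, dark
Reagents that add atoms: N-iodosuccinimide, O=C1CCC(=O)N1I
Why: Electrophilic aromatic iodination; the phloroglucinol triether ring is far more nucleophilic than the ester-deactivated phenol ring under neutral conditions. Its two free positions are equivalent, and the first iodine slows a second substitution.

Step 8
Reactants: 15 methyl 3-[4-(benzyloxy)-3-iodo-2,6-bis(methoxymethoxy)phenyl]-4-hydroxybenzoate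
Product: 17 methyl 3-[3-acetyl-4-(benzyloxy)-2,6-dihydroxyphenyl]-4-hydroxybenzoate, via ethyl enol ether 16 (not isolated)
Conditions: Bu3SnC(OEt)=CH2 (1.5 equiv), PdCl2(PPh3)2 (5 mol %), dioxane, 100 °C; then 3 M aq HCl, MeOH, 50 °C
Reagents that add atoms: tributyl(1-ethoxyvinyl)stannane, CCCC[Sn](CCCC)(CCCC)C(=C)OCC; water, O
Why: Stille coupling with an acetyl anion equivalent tolerates the ester, the free phenol and all ethers. The acid treatment hydrolyses the enol ether to the methyl ketone and cleaves both MOM acetals, while the benzyl ether and the methyl ester persist in methanolic HCl.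

Step 9
Reactants: 17 methyl 3-[3-acetyl-4-(benzyloxy)-2,6-dihydroxyphenyl]-4-hydroxybenzoate
Product: 18 methyl 3-[3-acetyl-4,6-bis(benzyloxy)-2-hydroxyphenyl]-4-(benzyloxy)benzoate
Conditions: BnBr (2.1 equiv), K2CO3 (2.5 equiv), DMF, rt
Reagents that add atoms: benzyl bromide, BrCc1ccccc1
Why: Chelation-controlled selective Williamson etherification; the hydroxyl beside the acetyl group is hydrogen-bonded to the ketone and flanked on both sides, so it stays free. The hydroxyls para to the ketone and para to the ester are the acidic, reactive ones.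

Step 10
Reactants: 18 methyl 3-[3-acetyl-4,6-bis(benzyloxy)-2-hydroxyphenyl]-4-(benzyloxy)benzoate; 19 4-(benzyloxy)benzaldehyde
Product: 20 4-(benzyloxy)-3-{4,6-bis(benzyloxy)-3-[(E)-3-(4-benzyloxyphenyl)prop-2-enoyl]-2-hydroxyphenyl}benzoic acid
Conditions: 19 (1.3 equiv), KOH (50% aq, excess), EtOH/THF, rt; then 1 M HCl, 0 °C
Reagents that add atoms: potassium hydroxide, [K+].[OH-]
Why: Claisen–Schmidt condensation of a 2'-hydroxy-4',6'-dialkoxyacetophenone with a non-enolisable aldehyde; E1cB dehydration gives the conjugated E-enone under thermodynamic control. The excess hydroxide saponifies the unhindered methyl benzoate in the same operation and so sets the acid level needed in step 13.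

Step 11
Reactants: 20 4-(benzyloxy)-3-{4,6-bis(benzyloxy)-3-[(E)-3-(4-benzyloxyphenyl)prop-2-enoyl]-2-hydroxyphenyl}benzoic acid
Product: 21 4-(benzyloxy)-3-{5,7-bis(benzyloxy)-2-[4-(benzyloxy)phenyl]-4-oxo-4H-chromen-8-yl}benzoic acid
Conditions: I2 (0.2 equiv), DMSO, 130 °C
Reagents that add atoms: none
Why: Iodine/DMSO oxidative cyclisation of a 2'-hydroxychalcone: oxa-Michael closure, then iodination and dehydroiodination, with DMSO as terminal oxidant. Only one hydroxyl is free, so only the 8''-linked flavone can form; aryl benzyl ethers and the carboxylic acid are tolerated.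

Step 12
Reactants: 22 2',4',6'-trihydroxyacetophenone
Product: 23 2',6'-dihydroxy-4'-methoxyacetophenone
Conditions: Me2SO4 (1.0 equiv), K2CO3 (1.1 equiv), acetone, reflux
Reagents that add atoms: dimethyl sulfate, COS(=O)(=O)OC
Why: Selective O-methylation; the 4'-hydroxyl is the only one not hydrogen-bonded to the ketone and is the most acidic, so one equivalent of the methylating agent reacts there.

Step 13
Reactants: 21 4-(benzyloxy)-3-{5,7-bis(benzyloxy)-2-[4-(benzyloxy)phenyl]-4-oxo-4H-chromen-8-yl}benzoic acid; 23 2',6'-dihydroxy-4'-methoxyacetophenone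
Product: 26 1-(2,6-dihydroxy-4-methoxyphenyl)-3-{4-(benzyloxy)-3-[5,7-bis(benzyloxy)-2-(4-benzyloxyphenyl)-4-oxo-4H-chromen-8-yl]phenyl}propane-1,3-dione, via acid chloride 24 (not isolated), via trilithium salt 25 (not isolated)
Conditions: 21, (COCl)2 (1.5 equiv), DMF (cat.), CH2Cl2, 0 °C to rt, evaporate; 23 (1.3 equiv), LiN(SiMe3)2 (5.2 equiv), THF, −78 to −10 °C; add 24 in THF, −78 °C to rt; 1 M HCl
Reagents that add atoms: none
Why: Direct C-acylation of the lithium polyanion of an unprotected hydroxyacetophenone with an aroyl chloride, the one-flask form of the Baker–Venkataraman synthesis. Any O-acylation is corrected in situ by acyl migration to the enolate carbon under the excess base, and the extra equivalent of base takes up the acidic diketone. At low temperature the acid chloride is far more electrophilic than the flavone of unit 2.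

Step 14
Reactants: 26 1-(2,6-dihydroxy-4-methoxyphenyl)-3-{4-(benzyloxy)-3-[5,7-bis(benzyloxy)-2-(4-benzyloxyphenyl)-4-oxo-4H-chromen-8-yl]phenyl}propane-1,3-dione
Product: 27 4',5'',7'',4'''-tetra-O-benzylsequoiaflavone
Conditions: p-TsOH·H2O (0.2 equiv), toluene, 90 °C
Reagents that add atoms: none
Why: Acid-catalysed cyclodehydration of a 1-(2-hydroxyaryl)-1,3-diketone; either of the two equivalent phenols adds to the aroyl carbonyl and water is lost, and the other remains as the chelated 5-OH. The catalytic sulfonic acid is too mild for Wessely–Moser isomerisation, and stray loss of a benzyl group would be harmless because the next step removes them all.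

Step 15
Reactants: 27 4',5'',7'',4'''-tetra-O-benzylsequoiaflavone
Product: 28 sequoiaflavone
Conditions: H2 (1 atm), 10% Pd/C, THF/MeOH, rt
Reagents that add atoms: none
Why: Catalytic hydrogenolysis of aryl benzyl ethers; the aryl methyl ether is inert. The C2=C3 bonds, part of vinylogous esters, are reduced much more slowly at atmospheric pressure, so the reaction is stopped after uptake of four equivalents of hydrogen.

## Compound list

1 | phloroglucinol | Oc1cc(O)cc(O)c1 | starting material
2 | 3,5-bis(methoxymethoxy)phenol | COCOc1cc(O)cc(OCOC)c1 | intermediate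
3 | 1-(benzyloxy)-3,5-bis(methoxymethoxy)benzene | COCOc1cc(OCc2ccccc2)cc(OCOC)c1 | intermediate
4 | [4-(benzyloxy)-2,6-bis(methoxymethoxy)phenyl]lithium | [Li]c1c(OCOC)cc(OCc2ccccc2)cc1OCOC | intermediate
5 | 2-[4-(benzyloxy)-2,6-bis(methoxymethoxy)phenyl]ethanol | OCCc1c(OCOC)cc(OCc2ccccc2)cc1OCOC | intermediate
6 | [4-(benzyloxy)-2,6-bis(methoxymethoxy)phenyl]acetaldehyde | O=CCc1c(OCOC)cc(OCc2ccccc2)cc1OCOC | intermediate
7 | [4-(benzyloxy)-2,6-bis(methoxymethoxy)phenyl]acetic acid | OC(=O)Cc1c(OCOC)cc(OCc2ccccc2)cc1OCOC | intermediate
8 | dilithium enediolate of 7 | [Li]OC(O[Li])=Cc1c(OCOC)cc(OCc2ccccc2)cc1OCOC | intermediate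
9 | 2-[4-(benzyloxy)-2,6-bis(methoxymethoxy)phenyl]-1,1-bis(trimethylsilyloxy)ethene | C[Si](C)(C)OC(O[Si](C)(C)C)=Cc1c(OCOC)cc(OCc2ccccc2)cc1OCOC | intermediate
10 | methyl coumalate | COC(=O)c1ccc(=O)oc1 | starting material
11 | methyl 7-[4-(benzyloxy)-2,6-bis(methoxymethoxy)phenyl]-3-oxo-8,8-bis(trimethylsilyloxy)-2-oxabicyclo[2.2.2]oct-5-ene-6-carboxylate (racemic, endo/exo mixture, stereocentres transient) | O=C1OC2C(C(=O)OC)=CC1C(O[Si](C)(C)C)(O[Si](C)(C)C)C2c3c(OCOC)cc(OCc4ccccc4)cc3OCOC | intermediate
12 | methyl 3-[4-(benzyloxy)-2,6-bis(methoxymethoxy)phenyl]-4,4-bis(trimethylsilyloxy)cyclohexa-1,5-diene-1-carboxylate (racemic, stereocentre transient) | COC(=O)C1=CC(c2c(OCOC)cc(OCc3ccccc3)cc2OCOC)C(O[Si](C)(C)C)(O[Si](C)(C)C)C=C1 | intermediate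
13 | methyl 3-[4-(benzyloxy)-2,6-bis(methoxymethoxy)phenyl]-4-(trimethylsilyloxy)benzoate | COC(=O)c1ccc(O[Si](C)(C)C)c(c1)-c1c(OCOC)cc(OCc2ccccc2)cc1OCOC | intermediate
14 | methyl 3-[4-(benzyloxy)-2,6-bis(methoxymethoxy)phenyl]-4-hydroxybenzoate | COC(=O)c1ccc(O)c(c1)-c1c(OCOC)cc(OCc2ccccc2)cc1OCOC | intermediate
15 | methyl 3-[4-(benzyloxy)-3-iodo-2,6-bis(methoxymethoxy)phenyl]-4-hydroxybenzoate | COC(=O)c1ccc(O)c(c1)-c1c(OCOC)cc(OCc2ccccc2)c(I)c1OCOC | intermediate
16 | methyl 3-[4-(benzyloxy)-3-(1-ethoxyvinyl)-2,6-bis(methoxymethoxy)phenyl]-4-hydroxybenzoate | COC(=O)c1ccc(O)c(c1)-c1c(OCOC)cc(OCc2ccccc2)c(C(=C)OCC)c1OCOC | intermediate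
17 | methyl 3-[3-acetyl-4-(benzyloxy)-2,6-dihydroxyphenyl]-4-hydroxybenzoate | COC(=O)c1ccc(O)c(c1)-c1c(O)cc(OCc2ccccc2)c(C(C)=O)c1O | intermediate
18 | methyl 3-[3-acetyl-4,6-bis(benzyloxy)-2-hydroxyphenyl]-4-(benzyloxy)benzoate | COC(=O)c1ccc(OCc2ccccc2)c(c1)-c1c(OCc2ccccc2)cc(OCc2ccccc2)c(C(C)=O)c1O | intermediate
19 | 4-(benzyloxy)benzaldehyde | O=Cc1ccc(OCc2ccccc2)cc1 | starting material
20 | 4-(benzyloxy)-3-{4,6-bis(benzyloxy)-3-[(E)-3-(4-benzyloxyphenyl)prop-2-enoyl]-2-hydroxyphenyl}benzoic acid | OC(=O)c1ccc(OCc2ccccc2)c(c1)-c1c(OCc2ccccc2)cc(OCc2ccccc2)c(C(=O)/C=C/c2ccc(OCc3ccccc3)cc2)c1O | intermediate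
21 | 4-(benzyloxy)-3-{5,7-bis(benzyloxy)-2-[4-(benzyloxy)phenyl]-4-oxo-4H-chromen-8-yl}benzoic acid | OC(=O)c1ccc(OCc2ccccc2)c(c1)-c1c(OCc2ccccc2)cc(OCc2ccccc2)c2c(=O)cc(-c3ccc(OCc4ccccc4)cc3)oc12 | intermediate
22 | 2',4',6'-trihydroxyacetophenone | CC(=O)c1c(O)cc(O)cc1O | starting material
23 | 2',6'-dihydroxy-4'-methoxyacetophenone | COc1cc(O)c(C(C)=O)c(O)c1 | intermediate
24 | 4-(benzyloxy)-3-{5,7-bis(benzyloxy)-2-[4-(benzyloxy)phenyl]-4-oxo-4H-chromen-8-yl}benzoyl chloride | ClC(=O)c1ccc(OCc2ccccc2)c(c1)-c1c(OCc2ccccc2)cc(OCc2ccccc2)c2c(=O)cc(-c3ccc(OCc4ccccc4)cc3)oc12 | intermediate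
25 | trilithium salt of 23 (bis-phenoxide enolate) | COc1cc(O[Li])c(C(=C)O[Li])c(O[Li])c1 | intermediate
26 | 1-(2,6-dihydroxy-4-methoxyphenyl)-3-{4-(benzyloxy)-3-[5,7-bis(benzyloxy)-2-(4-benzyloxyphenyl)-4-oxo-4H-chromen-8-yl]phenyl}propane-1,3-dione | COc1cc(O)c(C(=O)CC(=O)c2ccc(OCc3ccccc3)c(c2)-c2c(OCc3ccccc3)cc(OCc3ccccc3)c3c(=O)cc(-c4ccc(OCc5ccccc5)cc4)oc23)c(O)c1 | intermediate
27 | 4',5'',7'',4'''-tetra-O-benzylsequoiaflavone (5,7-bis(benzyloxy)-8-[2-(benzyloxy)-5-(5-hydroxy-7-methoxy-4-oxo-4H-chromen-2-yl)phenyl]-2-[4-(benzyloxy)phenyl]-4H-chromen-4-one) | COc1cc(O)c2c(=O)cc(-c3ccc(OCc4ccccc4)c(-c4c(OCc5ccccc5)cc(OCc5ccccc5)c5c(=O)cc(-c6ccc(OCc7ccccc7)cc6)oc45)c3)oc2c1 | intermediate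
28 | sequoiaflavone | COc1cc(O)c2c(=O)cc(-c3ccc(O)c(-c4c(O)cc(O)c5c(=O)cc(-c6ccc(O)cc6)oc45)c3)oc2c1 | target

## Step count and least certain steps

Total: 15 steps. Longest linear sequence: 14 steps, from phloroglucinol 1 through steps 1 to 11 and 13 to 15. Step 12 is a one-step side branch.

**Step 6 (key step).**
- *Risk:* the most likely failure is a cycloaddition too slow to compete with thermal decay of the partners. The two ortho MOM ethers twist the aryl group of 9 out of the alkene plane, so it shields both faces of the nucleophilic carbon.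
- At the temperature then required, three processes compete: self-dimerisation of the pyranone, oxygen-to-carbon silyl migration in the ketene acetal, and protonation of the ketene acetal by silanol that escapes capture.
- If the reaction runs stepwise, the conjugate adduct may open the pyranone ring instead of closing the carbocycle.
- *Fallback:* it sets out from 3 and returns at 14, giving up the ring construction for a cross-coupling. Compound 3 is lithiated to 4 as in step 3 and quenched with 2-isopropoxy-4,4,5,5-tetramethyl-1,3,2-dioxaborolane. This gives 2-[4-(benzyloxy)-2,6-bis(methoxymethoxy)phenyl]-4,4,5,5-tetramethyl-1,3,2-dioxaborolane F1. Suzuki–Miyaura coupling with commercial methyl 4-hydroxy-3-iodobenzoate (Pd(OAc)2, SPhos, K3PO4, toluene/H2O, 90 °C) then gives 14.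

**Step 3.**
- *Risk:* metalation may be incompletely regioselective, with attack next to the benzyloxy group or at the benzylic CH2. The doubly chelated, hindered aryllithium may also open the epoxide sluggishly.
- *Fallback:* it sets out from 1 and returns at 5, taking the aryl–carbon bond from a symmetric formylation instead of from metalation.
  - Vilsmeier–Haack formylation of 1 (POCl3, DMF) gives 2,4,6-trihydroxybenzaldehyde F2.
  - Benzylation of its only unchelated hydroxyl (BnBr, K2CO3, DMF) gives 4-(benzyloxy)-2,6-dihydroxybenzaldehyde F3.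
  - MOMCl with NaH gives 4-(benzyloxy)-2,6-bis(methoxymethoxy)benzaldehyde F4.
  - Wittig methylenation (Ph3PCH3Br, KOt-Bu, THF) gives 5-(benzyloxy)-2-ethenyl-1,3-bis(methoxymethoxy)benzene F5.
  - Hydroboration–oxidation (9-BBN, then NaOH/H2O2) gives 5.

**Step 8.**
- *Risk:* the iodide sits between two alkoxy groups on a very electron-rich ring. Oxidative addition to zerovalent palladium and the following transmetalation are therefore slow, and reductive loss of iodine can overtake coupling.
- *Fallback:* it sets out from 14 and returns at 17, bypassing steps 7 and 8. Methanolic HCl removes the MOM groups to give methyl 3-[4-(benzyloxy)-2,6-dihydroxyphenyl]-4-hydroxybenzoate F6. The symmetric resorcinol ring of F6 is then C-acetylated under Friedel–Crafts/Fries conditions (Ac2O, BF3·OEt2), and any phenolic acetate is methanolysed (K2CO3, MeOH) in the work-up. The price is exposure of the benzyl ether to a Lewis acid.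

**Step 13.**
- *Risk:* the trilithium salt may be poorly soluble. Acylation may stop at oxygen or occur twice, which wastes the advanced acid chloride.
- *Fallback:* it sets out from 23 and 21 and returns at 28, using the classical stepwise Baker–Venkataraman sequence on a protected partner.
  - Monobenzylation of 23 (BnBr, K2CO3, acetone) gives 2'-(benzyloxy)-6'-hydroxy-4'-methoxyacetophenone F7.
  - Carbodiimide esterification with 21 (EDC, DMAP, CH2Cl2) gives the aryl ester F8.
  - KOt-Bu in THF moves the acyl group to carbon and gives the diketone F9.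
  - p-TsOH in toluene closes it to penta-O-benzylsequoiaflavone F10.
  - Hydrogenolysis as in step 15 gives 28.

## Further compounds

F1 | step 6 | 2-[4-(benzyloxy)-2,6-bis(methoxymethoxy)phenyl]-4,4,5,5-tetramethyl-1,3,2-dioxaborolane | CC1(C)OB(OC1(C)C)c1c(OCOC)cc(OCc2ccccc2)cc1OCOC
F2 | step 3 | 2,4,6-trihydroxybenzaldehyde | O=Cc1c(O)cc(O)cc1O
F3 | step 3 | 4-(benzyloxy)-2,6-dihydroxybenzaldehyde | O=Cc1c(O)cc(OCc2ccccc2)cc1O
F4 | step 3 | 4-(benzyloxy)-2,6-bis(methoxymethoxy)benzaldehyde | O=Cc1c(OCOC)cc(OCc2ccccc2)cc1OCOC
F5 | step 3 | 5-(benzyloxy)-2-ethenyl-1,3-bis(methoxymethoxy)benzene | C=Cc1c(OCOC)cc(OCc2ccccc2)cc1OCOC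
F6 | step 8 | methyl 3-[4-(benzyloxy)-2,6-dihydroxyphenyl]-4-hydroxybenzoate | COC(=O)c1ccc(O)c(c1)-c1c(O)cc(OCc2ccccc2)cc1O
F7 | step 13 | 2'-(benzyloxy)-6'-hydroxy-4'-methoxyacetophenone | COc1cc(O)c(C(C)=O)c(OCc2ccccc2)c1
F8 | step 13 | 2-acetyl-3-(benzyloxy)-5-methoxyphenyl 4-(benzyloxy)-3-{5,7-bis(benzyloxy)-2-[4-(benzyloxy)phenyl]-4-oxo-4H-chromen-8-yl}benzoate | COc1cc(OCc2ccccc2)c(C(C)=O)c(OC(=O)c2ccc(OCc3ccccc3)c(c2)-c2c(OCc3ccccc3)cc(OCc3ccccc3)c3c(=O)cc(-c4ccc(OCc5ccccc5)cc4)oc23)c1
F9 | step 13 | 1-[2-(benzyloxy)-6-hydroxy-4-methoxyphenyl]-3-{4-(benzyloxy)-3-[5,7-bis(benzyloxy)-2-(4-benzyloxyphenyl)-4-oxo-4H-chromen-8-yl]phenyl}propane-1,3-dione | COc1cc(O)c(C(=O)CC(=O)c2ccc(OCc3ccccc3)c(c2)-c2c(OCc3ccccc3)cc(OCc3ccccc3)c3c(=O)cc(-c4ccc(OCc5ccccc5)cc4)oc23)c(OCc2ccccc2)c1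
F10 | step 13 | 5,4',5'',7'',4'''-penta-O-benzylsequoiaflavone | COc1cc(OCc2ccccc2)c2c(=O)cc(-c3ccc(OCc4ccccc4)c(-c4c(OCc5ccccc5)cc(OCc5ccccc5)c5c(=O)cc(-c6ccc(OCc7ccccc7)cc6)oc45)c3)oc2c1
A1 | alternative 1 | 1-(2,6-difluoro-4-methoxyphenyl)ethanone | COc1cc(F)c(C(C)=O)c(F)c1
A2 | alternative 1 | 1-(2,6-difluoro-4-methoxyphenyl)-3-{4-(benzyloxy)-3-[5,7-bis(benzyloxy)-2-(4-benzyloxyphenyl)-4-oxo-4H-chromen-8-yl]phenyl}propane-1,3-dione | COc1cc(F)c(C(=O)CC(=O)c2ccc(OCc3ccccc3)c(c2)-c2c(OCc3ccccc3)cc(OCc3ccccc3)c3c(=O)cc(-c4ccc(OCc5ccccc5)cc4)oc23)c(F)c1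
A3 | alternative 1 | 5-fluoro-5-deoxy-tetra-O-benzylsequoiaflavone | COc1cc(F)c2c(=O)cc(oc2c1)-c1ccc(OCc2ccccc2)c(c1)-c1c(OCc2ccccc2)cc(OCc2ccccc2)c2c(=O)cc(-c3ccc(OCc4ccccc4)cc3)oc12
A4 | alternative 2 | methyl 6-[2-(benzyloxy)-5-bromophenyl]-3,5-dioxohexanoate | COC(=O)CC(=O)CC(=O)Cc1cc(Br)ccc1OCc1ccccc1
A5 | alternative 2 | 2-[2-(benzyloxy)-5-bromophenyl]benzene-1,3,5-triol | Oc1cc(O)c(c(O)c1)-c1cc(Br)ccc1OCc1ccccc1
A6 | alternative 3 | triacetic acid lactone (4-hydroxy-6-methyl-2H-pyran-2-one) | Cc1cc(O)cc(=O)o1
A7 | alternative 3 | 4-hydroxy-6-[(E)-2-oxo-4-arylbut-3-enyl]-2H-pyran-2-one, aryl = 4-(benzyloxy)-3-[5,7-bis(benzyloxy)-2-(4-benzyloxyphenyl)-4-oxo-4H-chromen-8-yl]phenyl | O=c1cc(O)cc(CC(=O)/C=C/c2ccc(OCc3ccccc3)c(c2)-c2c(OCc3ccccc3)cc(OCc3ccccc3)c3c(=O)cc(-c4ccc(OCc5ccccc5)cc4)oc23)o1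
A8 | alternative 3 | 2',4',6'-trihydroxychalcone carrying tribenzylated unit 2 on its ring B | Oc1cc(O)c(C(=O)/C=C/c2ccc(OCc3ccccc3)c(c2)-c2c(OCc3ccccc3)cc(OCc3ccccc3)c3c(=O)cc(-c4ccc(OCc5ccccc5)cc4)oc23)c(O)c1
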